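Cuts (retrosynthesis): the three MOM ethers; C2–C1' (ring B off, back to an 8-geranylchromone); O1–C2 and C4–C4a together (ring C off); C8–C1'' (geranyl off). This leaves phloroglucinol.
Forward: ring A is bought, capped at O5 and O7, and C-geranylated next to its one free OH. Ring C is closed in one operation by a magnesium-templated (3+3) annulation, and ring B is added last.
Enabling feature: O1 of ring A lies between the geranyl-blocked C8 and, across C8a, the only open ortho carbon C4a. O1–C8a–C4a is therefore a 1,3-O,C-dinucleophile that fits the 1,3-dielectrophile C4–C3–C2 of (E)-3-ethoxyacryloyl chloride.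
Helpers: the ethoxy group keeps C2 at the vinylogous-ester level, so O1–C2 forms irreversibly and flat. It leaves as ethanol in the same flask, and the C2=C3 bond it leaves behind is used up in the next step.
Stereochemistry: C2 (S), the only stereocentre, is set by catalyst control in a rhodium-catalysed asymmetric 1,4-addition of the ring B boronic acid. The (E)-alkene comes with geranyl bromide.

Key step: step 3

Remark: flavanone numbering (O1, C2, C3, C4, C4a, C5 to C8, C8a; ring B C1' to C6'; geranyl from C1'') is used for all intermediates. Geranyl = (2E)-3,7-dimethylocta-2,6-dien-1-yl and MOM = methoxymethyl. The [C@H] centre of the target corresponds to 2S.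

Step 1
Reactants: 1 phloroglucinol (benzene-1,3,5-triol)
Product: 2 3,5-bis(methoxymethoxy)phenol
Conditions: NaH (2.0 equiv), MOMCl (2.0 equiv), DMF, 0 °C to rt
Reagents that add atoms: chloromethyl methyl ether (MOMCl), COCCl
Why: Williamson ether synthesis under stoichiometric control: the three hydroxyl groups of 1 are equivalent and MOMCl is a hard electrophile that alkylates oxygen, so two equivalents should favour the bis-ether, which is separable from the mono- and tris-ether, both of which can be fed back.

Step 2
Reactants: 2 3,5-bis(methoxymethoxy)phenol; 3 geranyl bromide, (2E)-1-bromo-3,7-dimethylocta-2,6-diene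
Product: 4 2-geranyl-3,5-bis(methoxymethoxy)phenol (geranyl between the free OH and one OMOM group)
Conditions: NaH (1.0 equiv), toluene, 0 °C to rt; then 3, rt to 40 °C
Reagents that add atoms: none
Why: C-alkylation of a phenoxide in a non-polar solvent: the tight sodium phenoxide ion pair in toluene shields oxygen and guides the SN2 displacement of the primary allylic bromide to an ortho carbon, the two ortho carbons of 2 are equivalent, and the (E)-alkene is not touched.

Step 3
Reactants: 4 2-geranyl-3,5-bis(methoxymethoxy)phenol; 5 (E)-3-ethoxyacryloyl chloride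
Product: 9 8-geranyl-5,7-bis(methoxymethoxy)-4H-chromen-4-one, via bromomagnesium phenolate 6 (not isolated), via hydroxyaryl ethoxyvinyl ketone 7 (not isolated), via 2-ethoxychromanone 8 (not isolated)
Conditions: EtMgBr (1.0 equiv), Et2O–toluene, 0 °C to rt, Et2O stripped; 5, toluene, 0 to 50 °C; then pyridinium p-toluenesulfonate (10 mol %), 60 °C, same flask
Reagents that add atoms: none
Why: EtMgBr turns 4 into the bromomagnesium phenolate 6, whose magnesium binds the carbonyl oxygen of 5 and hands the acyl carbon through a six-membered chelate to the ortho carbon C4a (C4–C4a bond), chloride going to magnesium and the ring proton to O1 to give 7. O1 then adds to the ethoxy-bearing C2 (O1–C2 bond, ring C closed in the 6-endo-trig mode) to give 8, and loss of ethanol under the mild pyridinium acid makes the closure irreversible and delivers chromone 9. The closest known reaction types are the ortho-specific C-acylation of halomagnesium phenolates with α,β-unsaturated acyl chlorides in non-polar solvents (a metal-templated Friedel–Crafts acylation) and the addition–elimination closure of ortho-hydroxyaryl β-alkoxy- or β-aminovinyl ketones to chromones. No stereocentre leaves the step: the C2 centre of 8 forms without control and is erased on purpose, so that C2 can be set afterwards by an irreversible C–C bond formation and not by a reversible oxa-Michael addition. The step needs C- over O-acylation (magnesium template, toluene), attack of the soft ring carbon at C4 and not at C2 (the donor ethoxy group deactivates C2), and the 8- and not the 6-geranyl series (C8 is blocked, C4a is the only ortho carbon within reach of the template, O5 and O7 are capped so that only O1 can close). Since no strong protic or Lewis acid is present, the geranyl chain and the MOM ethers should survive.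

Step 4
Reactants: 9 8-geranyl-5,7-bis(methoxymethoxy)-4H-chromen-4-one; 10 4-(methoxymethoxy)phenylboronic acid
Product: 11 (2S)-8-geranyl-5,7-bis(methoxymethoxy)-2-[4-(methoxymethoxy)phenyl]chroman-4-one
Conditions: [Rh(OH)(cod)]2 (2.5 mol %), (S)-MeO-F12-BIPHEP [(S)-6,6'-dimethoxybiphenyl-2,2'-diylbis{bis(3,4,5-trifluorophenyl)phosphane}] (5.5 mol %), 10 (excess), toluene–H2O, 40 °C
Reagents that add atoms: none
Why: Rhodium-catalysed asymmetric 1,4-addition of an arylboronic acid to a chromone (Hayashi–Miyaura reaction), a known entry to 5,7-dioxygenated flavanones: the aryl–rhodium species on the electron-poor (S)-biaryl bisphosphine should insert C2=C3 with the same facial sense as established for 2-cyclohexenone, which maps onto 2S here, water protonates the rhodium enolate before it can expel O1, and the isolated trisubstituted alkenes are inert.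

Step 5
Reactants: 11 (2S)-8-geranyl-5,7-bis(methoxymethoxy)-2-[4-(methoxymethoxy)phenyl]chroman-4-one
Product: 12 sophoraflavanone A, (2S)-8-geranyl-5,7-dihydroxy-2-(4-hydroxyphenyl)chroman-4-one
Conditions: aq HCl (3 M), MeOH, 50 °C
Reagents that add atoms: none
Why: Acid-catalysed acetal hydrolysis removes all three MOM ethers at once, the acidic medium avoids the base-induced retro-oxa-Michael opening that would racemise C2, and conditions of this kind are known to spare prenyl-type side chains on flavanones.

Compound list
1 | phloroglucinol (benzene-1,3,5-triol) | Oc1cc(O)cc(O)c1 | starting material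
2 | 3,5-bis(methoxymethoxy)phenol | COCOc1cc(O)cc(OCOC)c1 | intermediate
3 | geranyl bromide, (2E)-1-bromo-3,7-dimethylocta-2,6-diene | CC(C)=CCC/C(C)=C/CBr | starting material
4 | 2-geranyl-3,5-bis(methoxymethoxy)phenol | CC(C)=CCC/C(C)=C/Cc1c(O)cc(OCOC)cc1OCOC | intermediate
5 | (E)-3-ethoxyacryloyl chloride | CCO/C=C/C(=O)Cl | starting material
6 | bromomagnesium 2-geranyl-3,5-bis(methoxymethoxy)phenolate | CC(C)=CCC/C(C)=C/Cc1c(O[Mg]Br)cc(OCOC)cc1OCOC | intermediate
7 | (E)-3-ethoxy-1-[3-geranyl-2-hydroxy-4,6-bis(methoxymethoxy)phenyl]prop-2-en-1-one | CC(C)=CCC/C(C)=C/Cc1c(O)c(C(=O)/C=C/OCC)c(OCOC)cc1OCOC | intermediate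
8 | 2-ethoxy-8-geranyl-5,7-bis(methoxymethoxy)chroman-4-one (racemic, transient) | CC(C)=CCC/C(C)=C/Cc1c(OCOC)cc(OCOC)c2c1OC(OCC)CC2=O | intermediate
9 | 8-geranyl-5,7-bis(methoxymethoxy)-4H-chromen-4-one | CC(C)=CCC/C(C)=C/Cc1c(OCOC)cc(OCOC)c2c1OC=CC2=O | intermediate
10 | 4-(methoxymethoxy)phenylboronic acid | COCOc1ccc(B(O)O)cc1 | starting material
11 | (2S)-8-geranyl-5,7-bis(methoxymethoxy)-2-[4-(methoxymethoxy)phenyl]chroman-4-one | CC(C)=CCC/C(C)=C/Cc1c(OCOC)cc(OCOC)c2c1O[C@H](c1ccc(OCOC)cc1)CC2=O | intermediate
12 | sophoraflavanone A, (2S)-8-geranyl-5,7-dihydroxy-2-(4-hydroxyphenyl)chroman-4-one | CC(C)=CCC/C(C)=C/Cc1c(O)cc(O)c2c1O[C@H](c1ccc(O)cc1)CC2=O | target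

Total steps: 5. Longest linear sequence: 5 steps (1, 2, 4, 9, 11, 12).

Steps most likely to fail

Step 3. O-acylation of the phenolate may outrun the templated C-acylation. The MOM group next to the new carbonyl may also be lost through magnesium chelation. The fallback sets out from geranyl bromide 3 and comes back at chromone 9; it buys the aryl–carbonyl bond instead of making it.
- Commercial 2',4',6'-trihydroxyacetophenone is C-alkylated with 3 (KOH, MeOH, 0 °C to rt) to give 3-geranyl-2,4,6-trihydroxyacetophenone F1.
- MOMCl and iPr2NEt cap the unchelated hydroxyl and the less hindered of the two chelated ones. This gives 3-geranyl-2-hydroxy-4,6-bis(methoxymethoxy)acetophenone F2.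
- Condensation with N,N-dimethylformamide dimethyl acetal gives (E)-3-(dimethylamino)-1-[3-geranyl-2-hydroxy-4,6-bis(methoxymethoxy)phenyl]prop-2-en-1-one F3.
- F3 closes to 9 with loss of dimethylamine on silica gel or in warm acetic acid (classical enaminone chromone synthesis).

Step 4. Insertion of the electron-rich C2=C3 bond may be slow, the electron-rich boronic acid may protodeboronate, and facial selectivity may be poor. The fallback sets out from chromone 9 and comes back at 11; it sets C2 by reduction instead of by the C–C bond formation.
- An achiral catalyst, Pd(OCOCF3)2 with 2,2'-bipyridine, adds 10 to 9 and gives racemic 8-geranyl-5,7-bis(methoxymethoxy)-2-[4-(methoxymethoxy)phenyl]chroman-4-one F4.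
- Asymmetric transfer hydrogenation follows under dynamic kinetic resolution (RuCl[(S,S)-TsDPEN](p-cymene), HCO2H–DBU, MeCN, 40 °C). The base equilibrates C2 by retro-oxa-Michael and oxa-Michael steps, while only the 2S ketone fits the catalyst.
- This should funnel the material into cis-(2S,4S)-8-geranyl-5,7-bis(methoxymethoxy)-2-[4-(methoxymethoxy)phenyl]chroman-4-ol F5.
- Neutral oxidation of F5 with DMP in CH2Cl2 returns the ketone 11 without touching C2.

Step 2. O-alkylation and double alkylation may compete with mono-C-alkylation, and some attack may occur at the para carbon. The fallback sets out from phloroglucinol 1 (with 3) and comes back at 4; it reverses the order of events.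
- Free phloroglucinol, whose three ring CH positions are equivalent and strongly carbon-nucleophilic in aqueous KOH, is C-geranylated with 3 to give 2-geranylphloroglucinol F6.
- Two equivalents of NaH and MOMCl then cap the unhindered remote hydroxyl first and one of the two equivalent flanking hydroxyls second, which gives 4.

Further compounds
F1 | step 3 | 3-geranyl-2,4,6-trihydroxyacetophenone | CC(C)=CCC/C(C)=C/Cc1c(O)cc(O)c(C(C)=O)c1O
F2 | step 3 | 3-geranyl-2-hydroxy-4,6-bis(methoxymethoxy)acetophenone | CC(C)=CCC/C(C)=C/Cc1c(OCOC)cc(OCOC)c(C(C)=O)c1O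
F3 | step 3 | (E)-3-(dimethylamino)-1-[3-geranyl-2-hydroxy-4,6-bis(methoxymethoxy)phenyl]prop-2-en-1-one | CC(C)=CCC/C(C)=C/Cc1c(OCOC)cc(OCOC)c(C(=O)/C=C/N(C)C)c1O
F4 | step 4 | racemic 8-geranyl-5,7-bis(methoxymethoxy)-2-[4-(methoxymethoxy)phenyl]chroman-4-one | CC(C)=CCC/C(C)=C/Cc1c(OCOC)cc(OCOC)c2c1OC(c1ccc(OCOC)cc1)CC2=O
F5 | step 4 | cis-(2S,4S)-8-geranyl-5,7-bis(methoxymethoxy)-2-[4-(methoxymethoxy)phenyl]chroman-4-ol | CC(C)=CCC/C(C)=C/Cc1c(OCOC)cc(OCOC)c2c1O[C@H](c1ccc(OCOC)cc1)C[C@@H]2O
F6 | step 2 | 2-geranylphloroglucinol | CC(C)=CCC/C(C)=C/Cc1c(O)cc(O)cc1O
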